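The oxolane ring is disconnected at C3–C4 together with the exocyclic C7'–aryl bond. This is possible because ring carbon C4 bears the CH2 (C7') that ties the oxolane to the second trimethoxyphenyl ring, so an allyl ether on the C2 oxygen already contains C5, C4 and C7'. A nickel-catalysed radical cyclization–Negishi arylation of a β-iodo allyl ether with an arylzinc bromide closes the ring 5-exo, attaches the aryl group and sets C3 and C4 under control of the C2 stereocentre. The benzylic centre of the iodide comes from a Sharpless epoxide opened with allyl alcohol; the configuration at the iodide carbon is irrelevant.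

Key step: step 7

Remark: the oxolane is numbered O1, C2 (aryl), C3 (CH2O), C4 (benzyl), C5, with C7' the benzylic CH2; the benzylic carbon is labelled R in the open-chain intermediates and S in the oxolanes only because substituent priorities change, and the iodide is drawn as the epimer expected from inversion although either epimer serves.

Step 1
Reactants: 1 methyl (2E)-3-(3,4,5-trimethoxyphenyl)prop-2-enoate
Product: 2 (2E)-3-(3,4,5-trimethoxyphenyl)prop-2-en-1-ol
Conditions: iBu2AlH (2.5 equiv), CH2Cl2, −78 → 0 °C; aq. potassium sodium tartrate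
Reagents that add atoms: none
Why: Ester-to-alcohol reduction with iBu2AlH is a 1,2-hydride delivery that leaves the conjugated E-alkene and the aryl methyl ethers untouched, and no stereocentre is formed.

Step 2
Reactants: 2 (2E)-3-(3,4,5-trimethoxyphenyl)prop-2-en-1-ol
Product: 3 [(2S,3S)-3-(3,4,5-trimethoxyphenyl)oxiran-2-yl]methanol
Conditions: Ti(OiPr)4 (10 mol %), L-(+)-diisopropyl tartrate (12 mol %), t-BuOOH, 4 Å MS, CH2Cl2, −20 °C; aq. NaOH/NaCl work-up
Reagents that add atoms: tert-butyl hydroperoxide, CC(C)(C)OO
Why: Sharpless asymmetric epoxidation of an E-allylic alcohol, in which the complex formed from Ti(OiPr)4 and the L-(+)-tartrate delivers oxygen to the alkene face that gives the (2S,3S)-epoxy alcohol, the catalytic sieve-assisted protocol and basic work-up sparing the acid-sensitive aryl epoxide.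

Step 3
Reactants: 3 [(2S,3S)-3-(3,4,5-trimethoxyphenyl)oxiran-2-yl]methanol
Product: 4 tert-butyl(dimethyl){[(2S,3S)-3-(3,4,5-trimethoxyphenyl)oxiran-2-yl]methoxy}silane
Conditions: TBSCl, imidazole, CH2Cl2, 0 → 23 °C
Reagents that add atoms: tert-butyldimethylsilyl chloride (TBSCl), CC(C)(C)[Si](C)(C)Cl
Why: Standard silylation of a primary alcohol under mildly basic conditions that do not open the epoxide, and no stereocentre is touched.

Step 4
Reactants: 4 tert-butyl(dimethyl){[(2S,3S)-3-(3,4,5-trimethoxyphenyl)oxiran-2-yl]methoxy}silane; 5 prop-2-en-1-ol (allyl alcohol)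
Product: 6 (1R,2S)-3-{[tert-butyl(dimethyl)silyl]oxy}-1-(prop-2-en-1-yloxy)-1-(3,4,5-trimethoxyphenyl)propan-2-ol
Conditions: 5 (10 equiv), BF3·OEt2 (15 mol %), CH2Cl2, −40 → −20 °C; Et3N quench
Reagents that add atoms: none
Why: Lewis-acid-catalysed alcoholysis of an aryl epoxide, in which BF3 activation directs allyl alcohol to the benzylic carbon (the other epoxide carbon is deactivated by the adjacent silyloxymethyl group) with backside attack, so the (3S) centre is inverted to the (1R) ether and the carbinol centre stays (S); any benzylic epimer formed by ionisation is a diastereomer and is removed by chromatography.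

Step 5
Reactants: 6 (1R,2S)-3-{[tert-butyl(dimethyl)silyl]oxy}-1-(prop-2-en-1-yloxy)-1-(3,4,5-trimethoxyphenyl)propan-2-ol
Product: 7 tert-butyl{[(2R,3R)-2-iodo-3-(prop-2-en-1-yloxy)-3-(3,4,5-trimethoxyphenyl)propyl]oxy}dimethylsilane
Conditions: PPh3, I2, imidazole, toluene, 70 °C
Reagents that add atoms: iodine, II
Why: Garegg–Samuelsson (Appel-type) iodination, in which iodide displaces the oxyphosphonium salt of the secondary alcohol with inversion under neutral conditions that spare the silyl, allyl and aryl ethers; the configuration at this carbon is of no consequence because it becomes a planar radical in step 7.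

Step 6
Reactants: 8 5-bromo-1,2,3-trimethoxybenzene
Product: 10 (3,4,5-trimethoxyphenyl)zinc bromide as a titrated THF solution, via (3,4,5-trimethoxyphenyl)magnesium bromide 9 (not isolated)
Conditions: Mg, THF, 40 °C; then ZnBr2 (1.05 equiv), THF, 0 → 23 °C
Reagents that add atoms: zinc bromide, Br[Zn]Br
Why: Grignard formation by magnesium insertion into the aryl bromide followed by transmetalation with ZnBr2 gives the arylzinc halide free of alkyl halide by-products that could compete in the nickel step.

Step 7
Reactants: 7 tert-butyl{[(2R,3R)-2-iodo-3-(prop-2-en-1-yloxy)-3-(3,4,5-trimethoxyphenyl)propyl]oxy}dimethylsilane; 10 (3,4,5-trimethoxyphenyl)zinc bromide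
Product: 11 tert-butyl{[(2S,3R,4R)-4-(3,4,5-trimethoxybenzyl)-2-(3,4,5-trimethoxyphenyl)oxolan-3-yl]methoxy}dimethylsilane
Conditions: NiBr2(glyme) (10 mol %), 2,2':6',2''-terpyridine (12 mol %), 10 (2.5 equiv), THF, 23 °C
Reagents that add atoms: none
Why: Terpyridine-ligated monovalent nickel, carried as an arylnickel species after transmetalation from 10, abstracts iodine from 7 to give the secondary C3 radical (erasing the iodide configuration), which adds to the allyl alkene to form C3–C4; the resulting primary C7' radical is captured by arylnickel, and reductive elimination from trivalent nickel forms the C7'–aryl bond. The closest known reaction type is the nickel-catalysed tandem radical cyclization–Negishi arylation of alkene-tethered secondary alkyl iodides, β-iodo allyl ethers included, with arylzinc halides. The one ring, the oxolane, is closed by 5-exo-trig radical addition through a chair-like Beckwith–Houk transition state. C3 is set trans to the C2 aryl group, which sits pseudo-equatorial and pushes the silyloxymethyl group on the radical carbon to the opposite face, and C4 is set in the same transition state with its CH2 cis to the C3 substituent and trans to the C2 aryl group, the two preferences reinforcing each other to give (2S,3R,4R). The step needs cyclization to outrun direct arylation or reduction of the C3 radical, which the fast closure of a 3-oxahex-5-enyl radical and the low catalyst concentration should secure, and it needs diastereocontrol from C2, the only stereocentre that survives radical formation; the weaker of the two preferences is the cis relation at C3–C4, so a minor 3,4-trans isomer is expected and is removed by chromatography.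

Step 8
Reactants: 11 tert-butyl{[(2S,3R,4R)-4-(3,4,5-trimethoxybenzyl)-2-(3,4,5-trimethoxyphenyl)oxolan-3-yl]methoxy}dimethylsilane
Product: 12 [(2S,3R,4R)-4-(3,4,5-trimethoxybenzyl)-2-(3,4,5-trimethoxyphenyl)oxolan-3-yl]methanol (CNP0321241.1)
Conditions: Bu4NF, THF, 0 → 23 °C
Reagents that add atoms: none
Why: Fluoride-mediated desilylation, driven by Si–F bond formation, frees the primary alcohol without affecting the oxolane, the aryl methyl ethers or any stereocentre.

Compound list
1 | methyl (2E)-3-(3,4,5-trimethoxyphenyl)prop-2-enoate | COC(=O)/C=C/c1cc(OC)c(OC)c(OC)c1 | starting material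
2 | (2E)-3-(3,4,5-trimethoxyphenyl)prop-2-en-1-ol | OC/C=C/c1cc(OC)c(OC)c(OC)c1 | intermediate
3 | [(2S,3S)-3-(3,4,5-trimethoxyphenyl)oxiran-2-yl]methanol | OC[C@@H]1O[C@H]1c2cc(OC)c(OC)c(OC)c2 | intermediate
4 | tert-butyl(dimethyl){[(2S,3S)-3-(3,4,5-trimethoxyphenyl)oxiran-2-yl]methoxy}silane | CC(C)(C)[Si](C)(C)OC[C@@H]1O[C@H]1c2cc(OC)c(OC)c(OC)c2 | intermediate
5 | prop-2-en-1-ol (allyl alcohol) | C=CCO | starting material
6 | (1R,2S)-3-{[tert-butyl(dimethyl)silyl]oxy}-1-(prop-2-en-1-yloxy)-1-(3,4,5-trimethoxyphenyl)propan-2-ol | C=CCO[C@H](c1cc(OC)c(OC)c(OC)c1)[C@@H](O)CO[Si](C)(C)C(C)(C)C | intermediate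
7 | tert-butyl{[(2R,3R)-2-iodo-3-(prop-2-en-1-yloxy)-3-(3,4,5-trimethoxyphenyl)propyl]oxy}dimethylsilane | C=CCO[C@H](c1cc(OC)c(OC)c(OC)c1)[C@H](I)CO[Si](C)(C)C(C)(C)C | intermediate
8 | 5-bromo-1,2,3-trimethoxybenzene | COc1cc(Br)cc(OC)c1OC | starting material
9 | (3,4,5-trimethoxyphenyl)magnesium bromide | COc1cc([Mg]Br)cc(OC)c1OC | intermediate
10 | (3,4,5-trimethoxyphenyl)zinc bromide | COc1cc([Zn]Br)cc(OC)c1OC | intermediate
11 | tert-butyl{[(2S,3R,4R)-4-(3,4,5-trimethoxybenzyl)-2-(3,4,5-trimethoxyphenyl)oxolan-3-yl]methoxy}dimethylsilane | COc1cc(C[C@H]2CO[C@H](c3cc(OC)c(OC)c(OC)c3)[C@H]2CO[Si](C)(C)C(C)(C)C)cc(OC)c1OC | intermediate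
12 | [(2S,3R,4R)-4-(3,4,5-trimethoxybenzyl)-2-(3,4,5-trimethoxyphenyl)oxolan-3-yl]methanol | COc1cc(C[C@H]2CO[C@H](c3cc(OC)c(OC)c(OC)c3)[C@H]2CO)cc(OC)c1OC | target

Total step count: 8. Longest linear sequence: 7 steps (steps 1–5, 7 and 8); step 6 is a one-step side branch.

Steps most likely to fail

Step 7. The C3 radical may be arylated or reduced before it cyclizes, the alkylnickel may undergo β-alkoxy elimination, or control of the C3–C4 cis relation may be weak. The fallback sets out from 7 and returns at 11: the aryl group is placed on the alkene first and the ring is then closed reductively. Cross-metathesis of 7 with an excess of purchased 5-ethenyl-1,2,3-trimethoxybenzene (second-generation Grubbs catalyst, CH2Cl2, 40 °C) should give the iodo cinnamyl ether F1. Treatment with (Me3Si)3SiH and AIBN in toluene at 80 °C then generates the same C3 radical, which closes 5-exo onto the styrene-type alkene; the benzylic C7' radical takes hydrogen from the silane to give 11 under the same substrate control.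

Step 4. The electron-rich benzylic C–O bond may ionise, which gives partial retention and erodes configurational purity; a hydride shift to a carbonyl compound or loss of the silyl ether under the Lewis acid are further risks. The fallback sets out from 9 and returns at 6: the benzylic stereocentre is made by carbonyl addition and the allyl group is introduced by O-alkylation, so no substitution occurs at the benzylic carbon. Grignard reagent 9 is added to purchased (4S)-2,2-dimethyl-1,3-dioxolane-4-carbaldehyde in THF at −78 °C, if necessary after transmetalation with ClTi(OiPr)3 to raise the Felkin–Anh preference. The anti adduct, the dioxolanyl carbinol F2, is separated from its syn epimer by chromatography. NaH and allyl bromide in THF/DMF give the allyl ether F3, aqueous acetic acid at 40 °C removes the acetonide to give the diol F4, and TBSCl with imidazole at 0 °C silylates the primary hydroxyl to give 6.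

Step 5. Displacement at the hindered, doubly β-oxygenated carbon may be slow, so that elimination or a 1,2-shift through participation of the neighbouring aryl or ether group takes over; the silyl ether may also be lost on prolonged heating. The fallback sets out from 6 and returns at 11: the C3 radical is generated from the C–O bond and the iodide is never made. Cross-metathesis of 6 with 5-ethenyl-1,2,3-trimethoxybenzene (second-generation Grubbs catalyst, CH2Cl2, 40 °C) should give the hydroxy cinnamyl ether F5. PhOC(S)Cl, pyridine and DMAP in CH2Cl2 convert its secondary alcohol into the phenyl thionocarbonate F6. Bu3SnH and AIBN in toluene at 90 °C (Barton–McCombie conditions, slow addition) cleave the C3–O bond, and the radical cyclizes 5-exo onto the cinnamyl alkene before hydrogen transfer, giving 11.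

Further compounds
F1 | step 7 | tert-butyl{[(2R,3R)-2-iodo-3-(3,4,5-trimethoxyphenyl)-3-{[(2E)-3-(3,4,5-trimethoxyphenyl)prop-2-en-1-yl]oxy}propyl]oxy}dimethylsilane | COc1cc(/C=C/CO[C@H](c2cc(OC)c(OC)c(OC)c2)[C@H](I)CO[Si](C)(C)C(C)(C)C)cc(OC)c1OC
F2 | step 4 | (R)-[(4S)-2,2-dimethyl-1,3-dioxolan-4-yl](3,4,5-trimethoxyphenyl)methanol | O[C@H](c1cc(OC)c(OC)c(OC)c1)[C@@H]1COC(C)(C)O1
F3 | step 4 | (4S)-2,2-dimethyl-4-[(R)-(prop-2-en-1-yloxy)(3,4,5-trimethoxyphenyl)methyl]-1,3-dioxolane | C=CCO[C@H](c1cc(OC)c(OC)c(OC)c1)[C@@H]1COC(C)(C)O1
F4 | step 4 | (2S,3R)-3-(prop-2-en-1-yloxy)-3-(3,4,5-trimethoxyphenyl)propane-1,2-diol | C=CCO[C@H](c1cc(OC)c(OC)c(OC)c1)[C@@H](O)CO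
F5 | step 5 | (1R,2S)-3-{[tert-butyl(dimethyl)silyl]oxy}-1-(3,4,5-trimethoxyphenyl)-1-{[(2E)-3-(3,4,5-trimethoxyphenyl)prop-2-en-1-yl]oxy}propan-2-ol | COc1cc(/C=C/CO[C@H](c2cc(OC)c(OC)c(OC)c2)[C@@H](O)CO[Si](C)(C)C(C)(C)C)cc(OC)c1OC
F6 | step 5 | O-[(2S,3R)-1-{[tert-butyl(dimethyl)silyl]oxy}-3-(3,4,5-trimethoxyphenyl)-3-{[(2E)-3-(3,4,5-trimethoxyphenyl)prop-2-en-1-yl]oxy}propan-2-yl] O-phenyl carbonothioate | COc1cc(/C=C/CO[C@H](c2cc(OC)c(OC)c(OC)c2)[C@@H](OC(=S)Oc3ccccc3)CO[Si](C)(C)C(C)(C)C)cc(OC)c1OC
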